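**Retrosynthetic overview**

1. Target 34 comes from the 4β,6α-diol 26 by O6 protection, aroylation of the C4 tertiary alkoxide, O6 release, hydroxyl-directed C8=C9 epoxidation and debenzylation. Diol 26 comes from epoxy alcohol 23 by radical oxirane opening (sets C5), oxidation and Evans–Saksena reduction (sets C6).
2. Epoxy alcohol 23 comes from epoxy ketone 21 and iPrMgCl. Ketone 21 comes from enone 18 by CBS reduction, hydroxyl-directed epoxidation and re-oxidation. This relay is used because the two faces of the C5=C6 enone are nearly equivalent (C1 shows CH3 to one face and C10H2 to the other).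
3. Enone 18 comes from the Nazarov product 15 by Saegusa dehydrogenation (C5=C6) and selective hydrogenation of C2=C3.
4. Key disconnection, and the feature it rests on: in the five-membered ring C1–C2–C3–C4–C5, C4 is flanked by C3–C2 and by C5–C1. With C4 as a carbonyl and both flanks as alkenes this is divinyl ketone 14. A 4π closure between C1 and C2 builds the cyclopentenone onto the preformed seven-membered ring (C1, C5–C10) and creates the quaternary C1.
5. Ketone 14 comes from enol triflate 10, CO and stannane 13. Triflate 10 comes from cycloheptenone 8, made from alkynol 6 by 5-exo-dig cyclisation and Claisen ring expansion. Ring order: seven-membered ring, then five-membered ring, then the oxirane.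

Key step: step 7

Numbering used throughout: C1 = methyl-bearing ring-fusion carbon; C2, C3 = CH2; C4 = carbon that ends with the ester oxygen and the isopropyl group; C5 = ring-fusion CH; C6 = carbinol carbon; C7 = CH2; C8 (methyl) and C9 = oxirane carbons; C10 = CH2. β is the face of the C1 methyl group and α the opposite face. The SMILES strings in the compound list are definitive for configuration.

Assumption: the sense of induction of the chiral acid in step 7 cannot be predicted with confidence. The catalyst enantiomer that gives the (3aS) product would be fixed in a first screen, and the route is written for it.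

Remark: the ester is on the tertiary O4 and the C6 hydroxyl is free, as drawn. All steps after the aroylation are therefore kept neutral, so that the acyl group cannot migrate to O6 and the tertiary ester cannot ionise.

**Route**

Step 1
Reactants: 1 pentane-2,4-dione; 2 1-bromobut-2-yne
Product: 4 hept-5-yn-2-one, via 3-(but-2-yn-1-yl)pentane-2,4-dione 3 (not isolated)
Conditions: K2CO3, EtOH, reflux
Reagents that add atoms: none
Why: C-alkylation of the diketone followed in the same pot by retro-Claisen deacetylation with ethanol (alkylation–deacylation) should give the methyl ketone directly; no stereocentre is formed.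

Step 2
Reactants: 4 hept-5-yn-2-one; 5 vinylmagnesium bromide
Product: 6 (±)-3-methyloct-1-en-6-yn-3-ol
Conditions: THF, 0 °C; aq. NH4Cl
Reagents that add atoms: none
Why: Grignard 1,2-addition to a methyl ketone; the carbinol centre is racemic, which does not matter because it becomes sp2 in step 3.

Step 3
Reactants: 6 (±)-3-methyloct-1-en-6-yn-3-ol
Product: 8 (±)-2,5-dimethylcyclohept-4-en-1-one, via (Z)-2-ethylidene-5-methyl-5-vinyltetrahydrofuran 7 (not isolated)
Conditions: MeLi (10 mol %), phenetole, 170 °C
Reagents that add atoms: none
Why: The lithium alkoxide should add to the alkyne by 5-exo-dig anti-hydroalkoxylation, and the allyl vinyl ether unit of the resulting alkylidene tetrahydrofuran then undergoes Claisen rearrangement with ring expansion; the 2,5-placement of the methyl groups follows from connectivity, so no regioisomer can arise as it would in a cycloaddition with isoprene, and the racemic C2 centre is destroyed in step 4.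

Step 4
Reactants: 8 (±)-2,5-dimethylcyclohept-4-en-1-one
Product: 10 2,5-dimethylcyclohepta-1,4-dien-1-yl trifluoromethanesulfonate, via bromomagnesium 2,5-dimethylcyclohepta-1,4-dien-1-olate 9 (not isolated)
Conditions: iPr2NMgBr, Et2O, 23 °C, 12 h; then PhNTf2, THF, 23 to 40 °C
Reagents that add atoms: N-phenylbis(trifluoromethanesulfonimide), O=S(=O)(N(c1ccccc1)S(=O)(=O)C(F)(F)F)C(F)(F)F
Why: Bromomagnesium diisopropylamide should equilibrate the enolates toward the more substituted C1=C2 isomer (thermodynamic enolate formation), which PhNTf2 traps on oxygen as the tetrasubstituted enol triflate; the remote ring alkene cannot move into conjugation.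

Step 5
Reactants: 11 ethynyltrimethylsilane; 12 tributyltin hydride
Product: 13 (E)-trimethyl[2-(tributylstannyl)ethenyl]silane
Conditions: AIBN (cat.), neat, 80 °C
Reagents that add atoms: none
Why: Radical hydrostannylation of the terminal alkyne places tin on the terminal carbon and equilibrates to the (E)-alkene under the reaction conditions.

Step 6
Reactants: 10 2,5-dimethylcyclohepta-1,4-dien-1-yl trifluoromethanesulfonate; 13 (E)-trimethyl[2-(tributylstannyl)ethenyl]silane
Product: 14 (E)-1-(2,5-dimethylcyclohepta-1,4-dien-1-yl)-3-(trimethylsilyl)prop-2-en-1-one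
Conditions: Pd(PPh3)4 (5 mol %), LiCl, CO (3 atm), THF, 55 °C
Reagents that add atoms: carbon monoxide, [C-]#[O+]
Why: Carbonylative Stille coupling: oxidative addition of the vinyl triflate to zerovalent palladium, CO insertion and transfer of the alkenyl group from tin with retention of the (E) geometry should give the β-silyl divinyl ketone, with CO pressure suppressing direct coupling.

Step 7
Reactants: 14 (E)-1-(2,5-dimethylcyclohepta-1,4-dien-1-yl)-3-(trimethylsilyl)prop-2-en-1-one
Product: 15 (3aS,8aS)-3a,6-dimethyl-3a,4,7,8-tetrahydroazulen-1(8aH)-one (cis-fused; C4 ketone, C2=C3, C8=C9)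
Conditions: Zn(OTf)2 (10 mol %), 3,3'-bis(2,4,6-triisopropylphenyl)-H8-BINOL N-triflylphosphoramide (10 mol %, enantiomer as required for 15), PhOH (1.2 equiv), ClCH2CH2Cl, 40 °C
Reagents that add atoms: none
Why: Proposed new method: the zinc-bound ketone is a 3-oxidopentadienyl cation (C2=C3–C4–C5=C1) that should close by thermal conrotatory 4π electrocyclisation between C1 and C2, forming the five-membered ring C1–C5 on the existing cycloheptadiene; the oxyallyl cation then loses the silyl group from C2 (β-silicon effect), so the alkene appears only at C2=C3, and phenol protonates the zinc dienolate at C5. The closest known reaction type is the FeCl3-promoted silicon-directed Nazarov cyclisation of β-silyl divinyl ketones and its Lewis acid/chiral Brønsted acid variant, which sets tertiary β-centres; closure onto the fully substituted C1 terminus to give a quaternary centre under such catalysis is the untested extension. The ring closes in the 4π-conrotatory (Nazarov) mode. C1, the only centre that survives, is fixed by the sense of conrotation, which the chiral phosphoramide anion bound to the zinc–ketone complex must bias because the substrate is achiral; C5 should be cis because a cyclopentenone cannot hold a trans-fused seven-membered ring without strain, and it is erased in step 8. The step needs alkene regiocontrol (secured by silicon on C2), tolerance of the C8=C9 alkene (secured by the mild zinc Lewis acid) and enantioselectivity (the open risk).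

Step 8
Reactants: 15 (3aS,8aS)-3a,6-dimethyl-3a,4,7,8-tetrahydroazulen-1(8aH)-one
Product: 17 (S)-3a,6-dimethyl-4,7-dihydroazulen-1(3aH)-one (C4 ketone, C2=C3, C5=C6, C8=C9), via trimethylsilyl dienol ether 16 (not isolated)
Conditions: TMSOTf, Et3N, CH2Cl2, 0 °C; then Pd(OAc)2 (1.1 equiv), MeCN, 23 °C
Reagents that add atoms: none
Why: Soft enolisation can only occur at C5 (C1 is quaternary), and in the Saegusa oxidation the palladium enolate can only undergo β-hydride elimination toward C6, so the C5=C6 alkene forms regiospecifically and the C5 stereocentre is erased.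

Step 9
Reactants: 17 (S)-3a,6-dimethyl-4,7-dihydroazulen-1(3aH)-one
Product: 18 (R)-3a,6-dimethyl-3,3a,4,7-tetrahydroazulen-1(2H)-one (C4 ketone, C5=C6, C8=C9)
Conditions: H2 (1 atm), RhCl(PPh3)3 (5 mol %), benzene, 23 °C
Reagents that add atoms: none
Why: Homogeneous hydrogenation with RhCl(PPh3)3 should reduce only the cis-disubstituted C2=C3 alkene and leave the trisubstituted C5=C6 and C8=C9 alkenes, as in the selective 1,2-reduction of cross-conjugated steroidal dienones; no stereocentre is formed.

Step 10
Reactants: 18 (R)-3a,6-dimethyl-3,3a,4,7-tetrahydroazulen-1(2H)-one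
Product: 19 (1S,3aR)-3a,6-dimethyl-1,2,3,3a,4,7-hexahydroazulen-1-ol (C4–OH β)
Conditions: (R)-2-methyl-CBS-oxazaborolidine (20 mol %), catecholborane, toluene, −78 °C; aq. NaOH
Reagents that add atoms: none
Why: CBS reduction under catalyst control (alkylidene carbon C5 as the large group, C3H2 as the small group) should deliver hydride to the α face of C4 and give the (S)-carbinol; reagent control is chosen because the enone has no useful facial bias of its own, and catecholborane leaves the alkenes alone.

Step 11
Reactants: 19 (1S,3aR)-3a,6-dimethyl-1,2,3,3a,4,7-hexahydroazulen-1-ol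
Product: 20 5β,6β-epoxide of 19 (oxirane across C5–C6, syn to the C4–OH)
Conditions: VO(acac)2 (5 mol %), t-BuOOH, CH2Cl2, 0 °C
Reagents that add atoms: tert-butyl hydroperoxide, CC(C)(C)OO
Why: Hydroxyl-directed vanadium-catalysed epoxidation should deliver oxygen syn to the allylic C4–OH and only to C5=C6, since C8=C9 has no allylic hydroxyl; this sets C5 and C6 on the β face.

Step 12
Reactants: 20 5β,6β-epoxide of 19
Product: 21 5β,6β-epoxy C4 ketone
Conditions: Dess–Martin periodinane, pyridine, CH2Cl2, 0 to 23 °C
Reagents that add atoms: none
Why: Dess–Martin oxidation of the secondary alcohol; the relay centre C4 is removed after it has placed the oxirane on the β face, and the epoxy ketone has no epimerisable centre.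

Step 13
Reactants: 21 5β,6β-epoxy C4 ketone; 22 isopropylmagnesium chloride
Product: 23 4β-hydroxy-4α-isopropyl 5β,6β-epoxide
Conditions: CeCl3, THF, −78 °C
Reagents that add atoms: none
Why: 1,2-Addition of the organocerium reagent (CeCl3 suppresses enolisation, reduction and oxirane opening); with C5 now sp3, the nucleophile should approach C4 anti to the electronegative oxirane oxygen next to the carbonyl (polar 1,2-induction) and anti to the β methyl on C1, that is from the α face, giving 4β-OH and 4α-isopropyl.

Step 14
Reactants: 23 4β-hydroxy-4α-isopropyl 5β,6β-epoxide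
Product: 24 4β,6β-diol with 5α-H (trans ring fusion, C8=C9 intact)
Conditions: Cp2TiCl2 (2.5 equiv), Mn, H2O (10 equiv), THF, 23 °C
Reagents that add atoms: none
Why: Cp2TiCl (trivalent titanium) should open the oxirane homolytically at the more substituted C5–O bond (radical epoxide opening), and hydrogen-atom transfer from the Cp2TiCl–water complex to the C5 radical is expected anti to the bulky C6 titanium alkoxide and to the β groups on C1 and C4, giving 5α-H and leaving 6β-OH.

Step 15
Reactants: 24 4β,6β-diol with 5α-H
Product: 25 4β-hydroxy C6 ketone (trans-fused)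
Conditions: Dess–Martin periodinane, pyridine, CH2Cl2, 0 °C
Reagents that add atoms: none
Why: Dess–Martin oxidation of the secondary C6–OH beside the inert tertiary C4–OH under buffered, base-free conditions, so that the β,γ-unsaturated ketone is not conjugated with C8=C9 and the aldol does not fragment; the product is used crude in step 16.

Step 16
Reactants: 25 4β-hydroxy C6 ketone
Product: 26 4β,6α-diol (trans-fused, C8=C9 intact)
Conditions: Me4NBH(OAc)3, MeCN/AcOH, −30 °C
Reagents that add atoms: none
Why: Evans–Saksena reduction: boron binds the C4 hydroxyl and hydride is delivered intramolecularly to the β face of the C6 carbonyl, giving the 1,3-anti diol (6α-OH) in an acidic medium that does not enolise the ketone toward C7.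

Step 17
Reactants: 26 4β,6α-diol
Product: 27 6α-O-(4-methoxybenzyl) ether of 26
Conditions: NaH, 4-methoxybenzyl chloride, Bu4NI (cat.), DMF, 0 to 23 °C
Reagents that add atoms: 4-methoxybenzyl chloride, COc1ccc(CCl)cc1
Why: Williamson etherification of the less hindered secondary alkoxide; the tertiary C4 alkoxide is too hindered to be alkylated, and an ether is chosen because it cannot migrate to O4 in step 19.

Step 18
Reactants: 28 4-(benzyloxy)-3-methoxybenzoic acid
Product: 29 4-(benzyloxy)-3-methoxybenzoyl chloride
Conditions: (COCl)2, DMF (cat.), CH2Cl2, 0 to 23 °C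
Reagents that add atoms: oxalyl chloride, O=C(Cl)C(Cl)=O
Why: Acid chloride formation through the Vilsmeier-type chloroiminium catalyst; the benzyl and methyl ethers are inert.

Step 19
Reactants: 27 6α-O-(4-methoxybenzyl) ether of 26; 29 4-(benzyloxy)-3-methoxybenzoyl chloride
Product: 31 4β-[4-(benzyloxy)-3-methoxybenzoate] of 27, via potassium tertiary alkoxide 30 (not isolated)
Conditions: KN(SiMe3)2, THF, −78 °C; then 29, −78 to 23 °C
Reagents that add atoms: none
Why: O-Acylation of a preformed potassium alkoxide (nucleophilic acyl substitution) is the standard way to esterify a hindered tertiary alcohol; no stereocentre is touched.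

Step 20
Reactants: 31 4β-[4-(benzyloxy)-3-methoxybenzoate] of 27
Product: 32 6α-hydroxy 4β-[4-(benzyloxy)-3-methoxybenzoate] (C8=C9 intact)
Conditions: DDQ, CH2Cl2/pH 7 buffer, 0 °C
Reagents that add atoms: none
Why: Oxidative cleavage of the electron-rich 4-methoxybenzyl ether by DDQ (hydride abstraction, then hydrolysis of the oxocarbenium ion) under buffered neutral conditions should spare the tertiary ester, the aryl benzyl ether and the alkene and should not promote acyl migration to O6.

Step 21
Reactants: 32 6α-hydroxy 4β-[4-(benzyloxy)-3-methoxybenzoate]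
Product: 33 O-benzyl ether of the target (8α,9α-epoxide)
Conditions: VO(acac)2 (10 mol %), t-BuOOH, CH2Cl2, 0 to 23 °C
Reagents that add atoms: tert-butyl hydroperoxide, CC(C)(C)OO
Why: Hydroxyl-directed epoxidation: the homoallylic 6α-OH binds vanadium and should deliver oxygen to the α face of C8=C9, which is also the face remote from the β methyl on C1 and the β ester on C4.

Step 22
Reactants: 33 O-benzyl ether of the target
Product: 34 CNP0315707.1 (target; 1R,4R,5S,6S,8R,9S in the numbering above)
Conditions: H2 (1 atm), Pd/C, EtOAc, 23 °C
Reagents that add atoms: none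
Why: Hydrogenolysis of the aryl benzyl ether over Pd/C under neutral conditions; the trisubstituted oxirane and the tertiary ester should survive, and no base is present that could move the acyl group to O6.

**Compound list**

1 | pentane-2,4-dione | CC(=O)CC(C)=O | starting material
2 | 1-bromobut-2-yne | CC#CCBr | starting material
3 | 3-(but-2-yn-1-yl)pentane-2,4-dione | CC#CCC(C(C)=O)C(C)=O | intermediate
4 | hept-5-yn-2-one | CC#CCCC(C)=O | intermediate
5 | vinylmagnesium bromide | C=C[Mg]Br | starting material
6 | (±)-3-methyloct-1-en-6-yn-3-ol | CC#CCCC(C)(O)C=C | intermediate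
7 | (±)-(Z)-2-ethylidene-5-methyl-5-vinyltetrahydrofuran | C/C=C1/CCC(C)(C=C)O1 | intermediate
8 | (±)-2,5-dimethylcyclohept-4-en-1-one | CC1CC=C(C)CCC1=O | intermediate
9 | bromomagnesium 2,5-dimethylcyclohepta-1,4-dien-1-olate | CC1=C(O[Mg]Br)CCC(C)=CC1 | intermediate
10 | 2,5-dimethylcyclohepta-1,4-dien-1-yl trifluoromethanesulfonate | CC1=C(OS(=O)(=O)C(F)(F)F)CCC(C)=CC1 | intermediate
11 | ethynyltrimethylsilane | C#C[Si](C)(C)C | starting material
12 | tributyltin hydride | CCCC[SnH](CCCC)CCCC | starting material
13 | (E)-trimethyl[2-(tributylstannyl)ethenyl]silane | CCCC[Sn](CCCC)(CCCC)/C=C/[Si](C)(C)C | intermediate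
14 | (E)-1-(2,5-dimethylcyclohepta-1,4-dien-1-yl)-3-(trimethylsilyl)prop-2-en-1-one | C[Si](C)(C)/C=C/C(=O)C1=C(C)CC=C(C)CC1 | intermediate
15 | (3aS,8aS)-3a,6-dimethyl-3a,4,7,8-tetrahydroazulen-1(8aH)-one, cis-fused | O=C1C=C[C@]2(C)CC=C(C)CC[C@H]12 | intermediate
16 | trimethylsilyl dienol ether of 15 (C2=C3, C4(OSiMe3)=C5) | C[Si](C)(C)OC1=C2CCC(C)=CC[C@@]2(C)C=C1 | intermediate
17 | (S)-3a,6-dimethyl-4,7-dihydroazulen-1(3aH)-one | O=C1C=C[C@]2(C)CC=C(C)CC=C12 | intermediate
18 | (R)-3a,6-dimethyl-3,3a,4,7-tetrahydroazulen-1(2H)-one | O=C1CC[C@]2(C)CC=C(C)CC=C12 | intermediate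
19 | (1S,3aR)-3a,6-dimethyl-1,2,3,3a,4,7-hexahydroazulen-1-ol (C4–OH β) | O[C@H]1CC[C@]2(C)CC=C(C)CC=C21 | intermediate
20 | 5β,6β-epoxide of 19 | O[C@H]1CC[C@]2(C)CC=C(C)C[C@H]3O[C@@]312 | intermediate
21 | 5β,6β-epoxy C4 ketone | O=C1CC[C@]2(C)CC=C(C)C[C@H]3O[C@@]312 | intermediate
22 | isopropylmagnesium chloride | CC(C)[Mg]Cl | starting material
23 | 4β-hydroxy-4α-isopropyl 5β,6β-epoxide | O[C@@]1(C(C)C)CC[C@]2(C)CC=C(C)C[C@H]3O[C@@]312 | intermediate
24 | 4β,6β-diol, 5α-H, trans-fused | O[C@@]1(C(C)C)CC[C@]2(C)CC=C(C)C[C@@H](O)[C@H]21 | intermediate
25 | 4β-hydroxy C6 ketone, trans-fused | O[C@@]1(C(C)C)CC[C@]2(C)CC=C(C)CC(=O)[C@H]21 | intermediate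
26 | 4β,6α-diol, trans-fused | O[C@@]1(C(C)C)CC[C@]2(C)CC=C(C)C[C@H](O)[C@H]21 | intermediate
27 | 6α-O-(4-methoxybenzyl) ether of 26 | O[C@@]1(C(C)C)CC[C@]2(C)CC=C(C)C[C@H](OCc3ccc(OC)cc3)[C@H]21 | intermediate
28 | 4-(benzyloxy)-3-methoxybenzoic acid | COc1cc(C(=O)O)ccc1OCc1ccccc1 | starting material
29 | 4-(benzyloxy)-3-methoxybenzoyl chloride | COc1cc(C(=O)Cl)ccc1OCc1ccccc1 | intermediate
30 | potassium C4 alkoxide of 27 | [K]O[C@@]1(C(C)C)CC[C@]2(C)CC=C(C)C[C@H](OCc3ccc(OC)cc3)[C@H]21 | intermediate
31 | 4β-[4-(benzyloxy)-3-methoxybenzoate] of 27 | COc1cc(C(=O)O[C@@]2(C(C)C)CC[C@]3(C)CC=C(C)C[C@H](OCc4ccc(OC)cc4)[C@H]32)ccc1OCc1ccccc1 | intermediate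
32 | 6α-hydroxy 4β-[4-(benzyloxy)-3-methoxybenzoate], C8=C9 | COc1cc(C(=O)O[C@@]2(C(C)C)CC[C@]3(C)CC=C(C)C[C@H](O)[C@H]32)ccc1OCc1ccccc1 | intermediate
33 | O-benzyl ether of the target | COc1cc(C(=O)O[C@@]2(C(C)C)CC[C@]3(C)C[C@@H]4O[C@]4(C)C[C@H](O)[C@H]32)ccc1OCc1ccccc1 | intermediate
34 | CNP0315707.1 | COc1cc(C(=O)O[C@@]2(C(C)C)CC[C@]3(C)C[C@@H]4O[C@]4(C)C[C@H](O)[C@H]32)ccc1O | target

Total step count: 22. Longest linear sequence: 20 steps (steps 1–4, 6–17, 19–22).

**Steps most likely to fail**

Step 7. What may go wrong: the chiral acid may bias the sense of conrotation only weakly when the closing terminus is fully substituted. Slow closure would also leave time for acid-mediated isomerisation of the skipped diene. The fallback separates ring formation from absolute control and uses only known chemistry. It sets out from 14. FeCl3 (1.05 equiv, CH2Cl2, −30 to 0 °C), the classical silicon-directed Nazarov cyclisation, would give the racemic cis-fused enone F1. Steps 8 and 9, applied unchanged, would give the racemic silyl dienol ether F2 (not isolated), the racemic dienone F3 and the racemic enone F4. The CBS reduction of step 10, run to full conversion on the racemate, would then convert the two enantiomers into two diastereomeric allylic alcohols with the same (S) configuration at C4: compound 19 and the (1S,3aS) allylic alcohol F5. These are separated by chromatography, and the route is rejoined at 19.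

Step 19. What may go wrong: the tertiary alkoxide, flanked by the isopropyl group and the substituted C5, may acylate too slowly, so that the acid chloride is consumed by side reactions and 27 is recovered. The fallback forms the C4–O–acyl bond by an intramolecular redox step instead of an acylation. It sets out from 25. An Evans–Tishchenko reaction with 4-(benzyloxy)-3-methoxybenzaldehyde (3 equiv) and SmI2 (30 mol %) in THF at −10 °C would let the C4 hydroxyl add to the aldehyde. The samarium-bound hemiacetal would then pass its hydride to the β face of the C6 carbonyl. This should place the ester on O4 and the free hydroxyl on C6 in the 1,3-anti sense. The route is rejoined at 32, and steps 16, 17, 19 and 20 are bypassed. No compound outside the list is made on this path (F0).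

Step 13. What may go wrong: facial selectivity at C4 may be poor if the oxirane oxygen does not steer the nucleophile, or the magnesium and cerium salts may open the oxirane. The fallback reverses the order of addition and epoxidation. It sets out from 18. iPrMgCl/CeCl3 (THF, −78 °C) would add to the enone carbonyl to give the 4β-hydroxy-4α-isopropyl allylic alcohol F6 together with its C4 epimer F7, which are separated by chromatography. VO(acac)2/t-BuOOH epoxidation of F6, directed by the tertiary hydroxyl, would then give 23, where the route is rejoined.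

**Further compounds**

F1 | step 7 | racemic cis-fused enone (15 and its enantiomer) | O=C1C=C[C@]2(C)CC=C(C)CC[C@H]12.O=C1C=C[C@@]2(C)CC=C(C)CC[C@@H]12
F2 | step 7 | racemic trimethylsilyl dienol ether (16 and its enantiomer) | C[Si](C)(C)OC1=C2CCC(C)=CC[C@@]2(C)C=C1.C[Si](C)(C)OC1=C2CCC(C)=CC[C@]2(C)C=C1
F3 | step 7 | racemic dienone (17 and its enantiomer) | O=C1C=C[C@]2(C)CC=C(C)CC=C12.O=C1C=C[C@@]2(C)CC=C(C)CC=C12
F4 | step 7 | racemic enone (18 and its enantiomer) | O=C1CC[C@]2(C)CC=C(C)CC=C12.O=C1CC[C@@]2(C)CC=C(C)CC=C12
F5 | step 7 | (1S,3aS)-3a,6-dimethyl-1,2,3,3a,4,7-hexahydroazulen-1-ol | O[C@H]1CC[C@@]2(C)CC=C(C)CC=C21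
F0 | step 19 | none | none
F6 | step 13 | 4β-hydroxy-4α-isopropyl allylic alcohol (C5=C6, C8=C9) | O[C@@]1(C(C)C)CC[C@]2(C)CC=C(C)CC=C21
F7 | step 13 | C4 epimer of F6 | O[C@]1(C(C)C)CC[C@]2(C)CC=C(C)CC=C21
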